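Two partners still present together cannot leave a product curve flat, yet in the dusk run X stands at 60.2% and D at 10.2% after 10.0 min, with 29.6% of E in neither.

| setting | dusk | winter | dawn | Wednesday's | Sunday's | Monday's | Friday's |
|---|---|---|---|---|---|---|---|
| E | 5 mM | 5 mM | 5 mM | 5.0 mM | 5.0 mM (fed, over 4.0 min) | 5.0 mM | 5.0 mM |
| L | 4.75 mM | 6.6 mM | 10 mM | 4.75 mM (fed, over 4.0 min) | 4.75 mM | 4.75 mM | 4.75 mM |
| temperature | −10 °C | 5 °C | −10 °C |  | 5 °C | 5 °C |  |
| remark | run made earlier | run made earlier | run made earlier | the addition at −35 °C, then warmed to 5 °C; the feed brings no volume worth counting | all else is in the flask from the start; the feed brings no volume worth counting | everything together at the start | everything together at the start at −35 °C, warmed to 5 °C at 4.0 min |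
| time |  |  |  | 6.0 min | 6.0 min | 6.0 min | 6.0 min |

- dusk (time / min: X / %, D / %): 0.667: 33.4, 2.5; 2.00: 49.9, 5.1; 3.00: 53.6, 7.3; 5.00: 58.7, 9.4; 8.00: 59.7, 9.6; 10.0: 60.2, 10.2; 12.0: 60.1, 9.5
- winter (time / min: X / %, D / %): 0.250: 42.7, 5.4; 0.667: 56.0, 9.9; 1.33: 61.6, 12.2; 2.00: 61.5, 11.6; 3.00: 61.6, 12.4; 4.00: 62.0, 11.8; 5.00: 62.2, 12.4
- dawn (time / min: X / %, D / %): 1.33: 71.6, 5.4; 3.00: 78.9, 6.1; 4.00: 78.4, 6.9; 6.00: 78.7, 5.9; 8.00: 79.1, 5.9; 10.0: 79.3, 6.9

(each reading ± 0.5 percentage points)



* the flask that comes out highest in amount of X, in percent of the E charged; "all alike" if 1.5 percentage points covers them all (Wednesday's / Sunday's / Monday's / Friday's / all alike)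
* amount of X at the end, in percent of the E charged, Wednesday's
* amount of X at the end, in percent of the E charged, Sunday's
* amount of X at the end, in percent of the E charged, Monday's
* amount of X at the end, in percent of the E charged, Friday's

1. From dusk to dawn L goes up to twice its charge and the unaccounted share falls to 13.8%, about half, so I read that share as E wasted in competition with L.

2. The winter run, at 5 °C, gives waste per X times the starting cL/cE as 0.539; this is my waste number, an inverted selectivity factor. I take waste per X as W·cE/cL, but the cE there is my assumption, since the earlier runs share one charge of E, and this is the weak link.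

3. Monday's has cE/cL of 1.05, and with D per X of 0.199 from winter I get X of 56.6%.

4. In the winter run both partners fall, so I take E's fall as the products' share of their last reading, let L fall with X and D, and read from the first reading, by the second-order form, a time for E of 0.104 min at winter's starting cL. Midway through Sunday's feed, with L spent at winter's share of X and D, I put cL near 2.88 mM, which makes that time 0.238 min, so the feed of 1.25 mM min⁻¹ gives a cE of roughly 0.298 mM, a rough figure, since my constant lumps every loss of E at winter's higher cE into one term.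

5. Sunday's waste per X is then 0.0557, and its X is 79.7%, more than dusk's reading at the same charge, so I commit to Sunday's.

The forecast differs: it names Friday's, with 56%, 40%, 53% and 58% for Wednesday's, Sunday's, Monday's and Friday's, holding of Sunday's that “L sits with little E and wastes itself”.

The flasks give 51.7%, 59.7%, 52.1% and 58.1% in that order, so Sunday's stands highest.

    L + Q → D (k = 19.5 L mol⁻¹ s⁻¹, Ea = 49.0 kJ mol⁻¹)
    E + L → X (k = 9.70 L mol⁻¹ s⁻¹, Ea = 43.0 kJ mol⁻¹)
    E ⇌ Q (K = 1.40, k = 0.0141 s⁻¹, Ea = 70.0 kJ mol⁻¹, ΔH = −6.00 kJ mol⁻¹)
    Q → J (k = 0.0335 s⁻¹, Ea = 66.0 kJ mol⁻¹)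
    2 E → G (k = 3.48 L mol⁻¹ s⁻¹, Ea = 50.0 kJ mol⁻¹)
    (constants at 5 °C)

From Monday's to Sunday's, G per X at 6.00 min falls from 0.481 to 0.130, while J per X goes from 0.184 to 0.239. So I reforge the link: W·cE/cL is to be read as G per X, with J counted beside it.

In a neighbour of Sunday's charged with 2.0 mM of E, I put cL near 4.00 mM and cE at roughly 0.0859 mM, so W gives 0.0116. That flask ends with G per X of 0.0277 and X of 72.6%.

The data come from a simulation with made-up constants; noise was put on by code.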